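**Retrosynthetic overview**

1. Feature: in ring A the methoxy oxygen and the CH2CH2 bridge to ring B sit on carbons that are meta (1,3) to each other, with one bare CH between them. This is the pattern of a 6-alkylsalicylate that has lost its carboxyl group, so ring A is built rather than bought.
2. Target ⇐ tri-O-benzyl ether ⇐ (protodecarboxylation, ester hydrolysis, O-methylation, dehydrogenation) ⇐ 6-substituted 2-oxocyclohex-3-ene-1-carboxylate ⇐ ethyl acetoacetate + (E)-5-arylpent-2-enal, by Michael addition then aldol condensation (two C–C bonds, ring A).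
3. Enal ⇐ 3-arylpropanal + formyl ylide ⇐ hydrocinnamate ester ⇐ cinnamate/stilbene diaryl ether, with both C=C bonds reduced together by diimide.
4. Diaryl ether (ring B–O–ring C) ⇐ Ullmann coupling of a 4-bromostilbene (rings C and D, from a Horner–Wadsworth–Emmons reaction) with a ring B phenol cinnamate (from a Wittig reaction).
5. Ring order: rings B, C and D enter as bought arenes; ring A is the only ring formed, late, and is aromatised after closure.

Key step: step 8

Remark: the target is achiral, the only stereocentres on the route are racemic and are erased on aromatisation, the phosphonate and both stabilised ylides are taken as purchased, and Ar = 4-(benzyloxy)-3-{4-[2-(2,5-bis(benzyloxy)phenyl)ethyl]phenoxy}phenyl throughout.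

**Route**

Step 1
Reactants: 1 2,5-dihydroxybenzaldehyde
Product: 2 2,5-bis(benzyloxy)benzaldehyde
Conditions: BnBr (2.4 equiv), K2CO3, DMF, 60 °C
Reagents that add atoms: benzyl bromide, BrCc1ccccc1
Why: Williamson ether synthesis, in which carbonate in DMF benzylates both phenols (including the hydrogen-bonded ortho one) and leaves the aldehyde alone.

Step 2
Reactants: 2 2,5-bis(benzyloxy)benzaldehyde; 3 diethyl (4-bromobenzyl)phosphonate
Product: 4 (E)-1,4-bis(benzyloxy)-2-[2-(4-bromophenyl)ethenyl]benzene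
Conditions: KOtBu, THF, 0 °C to rt
Reagents that add atoms: none
Why: Horner–Wadsworth–Emmons olefination of a non-enolisable aryl aldehyde with a benzylic phosphonate anion should give the (E)-stilbene, with aryl bromide and benzyl ethers inert to the base.

Step 3
Reactants: 5 4-(benzyloxy)-3-hydroxybenzaldehyde; 6 ethyl (triphenylphosphoranylidene)acetate
Product: 7 ethyl (E)-3-[4-(benzyloxy)-3-hydroxyphenyl]prop-2-enoate
Conditions: PhMe, 90 °C
Reagents that add atoms: none
Why: Wittig olefination with a stabilised ylide tolerates the free phenol and should give the (E)-cinnamate.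

Step 4
Reactants: 4 (E)-1,4-bis(benzyloxy)-2-[2-(4-bromophenyl)ethenyl]benzene; 7 ethyl (E)-3-[4-(benzyloxy)-3-hydroxyphenyl]prop-2-enoate
Product: 8 ethyl (E)-3-[4-(benzyloxy)-3-{4-[(E)-2-(2,5-bis(benzyloxy)phenyl)ethenyl]phenoxy}phenyl]prop-2-enoate
Conditions: CuI (10 mol %), N,N-dimethylglycine hydrochloride (30 mol %), Cs2CO3 (2 equiv), 1,4-dioxane, 100 °C
Reagents that add atoms: none
Why: Ullmann-type copper-catalysed C–O coupling of an aryl bromide with a 2-alkoxyphenol, a pairing well established for this family of diaryl ethers, run under dry carbonate conditions that spare the ester and both alkenes.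

Step 5
Reactants: 8 ethyl (E)-3-[4-(benzyloxy)-3-{4-[(E)-2-(2,5-bis(benzyloxy)phenyl)ethenyl]phenoxy}phenyl]prop-2-enoate
Product: 9 ethyl 3-Ar-propanoate
Conditions: TsNHNH2 (excess, in portions), NaOAc, DME–H2O, reflux
Reagents that add atoms: none
Why: Diimide reduction, in which diimide released from the sulfonyl hydrazide delivers H2 by concerted syn transfer to both the stilbene and the cinnamate C=C and cannot hydrogenolyse the three benzyl ethers or reduce the ester.

Step 6
Reactants: 9 ethyl 3-Ar-propanoate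
Product: 10 3-Ar-propanal
Conditions: i-Bu2AlH (1.1 equiv), CH2Cl2, −78 °C; then MeOH, aq. potassium sodium tartrate (KNaC4H4O6)
Reagents that add atoms: none
Why: Partial reduction of an ester by i-Bu2AlH, whose tetrahedral aluminium hemiacetal persists at −78 °C and releases the aldehyde only on work-up.

Step 7
Reactants: 10 3-Ar-propanal; 11 (triphenylphosphoranylidene)acetaldehyde
Product: 12 (E)-5-Ar-pent-2-enal
Conditions: PhMe, 80 °C (ylide about 1.05 equiv)
Reagents that add atoms: none
Why: Wittig two-carbon homologation with the stabilised formyl ylide should give the (E)-enal, and near-stoichiometric ylide limits a second homologation of the product.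

Step 8
Reactants: 12 (E)-5-Ar-pent-2-enal; 13 ethyl acetoacetate
Product: 16 racemic trans ethyl (1R*,6S*)-6-(2-Ar-ethyl)-2-oxocyclohex-3-ene-1-carboxylate, via Michael adduct 14 (not isolated), via aldol adduct 15 (not isolated)
Conditions: 13 (1.5 equiv), NaOEt (0.3 equiv), EtOH–THF, slow addition of 12 at −10 °C, then rt; then TsOH·H2O (cat.), PhMe, 80 °C
Reagents that add atoms: none
Why: Under catalytic ethoxide the acetoacetate anion adds to C3 of the enal to give 14, proton transfer lets the methyl-ketone enolate attack the aldehyde to give 15, and loss of water (E1cB, finished by the acid stage) gives enone 16. The closest known reaction is the classical Michael–aldol annulation of acetoacetic esters with 2-alkenals to 6-alkyl-2-oxocyclohex-3-enecarboxylates, a Robinson-type sequence. The six-membered carbocycle closes by a 6-(enolendo)-exo-trig aldol, both enolate carbons lying inside the new ring, which is a favoured mode for enolates. The two new centres (C1 and C6) are racemic, C1 is epimerisable and should settle trans to the side chain, and both are erased in step 9, so no control is needed. The step needs 1,4-addition before any 1,2-addition and ring closure through the methyl carbon: the soft stabilised anion under reversible alkoxide conditions secures the first (aldol-type 1,2-adducts revert and no amine is present to drive a Knoevenagel condensation), and only the methyl carbon can reach the aldehyde through a six-membered transition state. Slow addition of 12 to excess 13 suppresses a second Michael addition.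

Step 9
Reactants: 16 racemic trans ethyl (1R*,6S*)-6-(2-Ar-ethyl)-2-oxocyclohex-3-ene-1-carboxylate
Product: 17 ethyl 2-hydroxy-6-(2-Ar-ethyl)benzoate
Conditions: DDQ (1.1 equiv), 1,4-dioxane, rt to 60 °C
Reagents that add atoms: none
Why: Quinone dehydrogenation, in which the readily enolised β-keto ester gives up hydride to DDQ and the resulting dienone tautomerises to the salicylate, whereas bibenzyl CH2 groups and benzyl ethers react with DDQ only on prolonged heating.

Step 10
Reactants: 17 ethyl 2-hydroxy-6-(2-Ar-ethyl)benzoate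
Product: 18 ethyl 2-methoxy-6-(2-Ar-ethyl)benzoate
Conditions: MeI, K2CO3, DMF, 50 °C
Reagents that add atoms: iodomethane, CI
Why: Williamson O-methylation, site-specific because the ring A hydroxyl is the only free phenol in the molecule.

Step 11
Reactants: 18 ethyl 2-methoxy-6-(2-Ar-ethyl)benzoate
Product: 19 2-methoxy-6-(2-Ar-ethyl)benzoic acid
Conditions: KOH (excess), DMSO–H2O, 110 °C; then aq. HCl
Reagents that add atoms: potassium hydroxide, [K+].[OH-]
Why: Saponification (BAc2) of a di-ortho-substituted benzoate needs poorly solvated hydroxide in DMSO, conditions to which aryl ethers and benzyl ethers are inert.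

Step 12
Reactants: 19 2-methoxy-6-(2-Ar-ethyl)benzoic acid
Product: 20 1,4-bis(benzyloxy)-2-{2-[4-(2-(benzyloxy)-5-[2-(3-methoxyphenyl)ethyl]phenoxy)phenyl]ethyl}benzene
Conditions: Ag2CO3 (10 mol %), AcOH (5 mol %), DMSO, 120 °C
Reagents that add atoms: none
Why: Silver-catalysed protodecarboxylation of an ortho-substituted benzoic acid, in which the twisted silver carboxylate extrudes CO2 and the aryl–silver species is protonated.

Step 13
Reactants: 20 1,4-bis(benzyloxy)-2-{2-[4-(2-(benzyloxy)-5-[2-(3-methoxyphenyl)ethyl]phenoxy)phenyl]ethyl}benzene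
Product: 21 2-{2-[4-(2-hydroxy-5-[2-(3-methoxyphenyl)ethyl]phenoxy)phenyl]ethyl}benzene-1,4-diol (target, CNP0211397.0)
Conditions: H2 (1 atm), 10% Pd/C, EtOAc–EtOH, rt
Reagents that add atoms: none
Why: Catalytic hydrogenolysis cleaves the three aryl benzyl ethers, while the aryl methyl ether, the diaryl ether and the two CH2CH2 bridges are inert.

**Compound list**

1 | 2,5-dihydroxybenzaldehyde | O=Cc1cc(O)ccc1O | starting material
2 | 2,5-bis(benzyloxy)benzaldehyde | O=Cc1cc(OCc2ccccc2)ccc1OCc3ccccc3 | intermediate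
3 | diethyl (4-bromobenzyl)phosphonate | CCOP(=O)(Cc1ccc(Br)cc1)OCC | starting material
4 | (E)-1,4-bis(benzyloxy)-2-[2-(4-bromophenyl)ethenyl]benzene | Brc1ccc(/C=C/c2cc(OCc3ccccc3)ccc2OCc4ccccc4)cc1 | intermediate
5 | 4-(benzyloxy)-3-hydroxybenzaldehyde | O=Cc1ccc(OCc2ccccc2)c(O)c1 | starting material
6 | ethyl (triphenylphosphoranylidene)acetate | CCOC(=O)C=P(c1ccccc1)(c2ccccc2)c3ccccc3 | starting material
7 | ethyl (E)-3-[4-(benzyloxy)-3-hydroxyphenyl]prop-2-enoate | CCOC(=O)/C=C/c1ccc(OCc2ccccc2)c(O)c1 | intermediate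
8 | ethyl (E)-3-[4-(benzyloxy)-3-{4-[(E)-2-(2,5-bis(benzyloxy)phenyl)ethenyl]phenoxy}phenyl]prop-2-enoate | CCOC(=O)/C=C/c1ccc(OCc2ccccc2)c(Oc3ccc(/C=C/c4cc(OCc5ccccc5)ccc4OCc6ccccc6)cc3)c1 | intermediate
9 | ethyl 3-[4-(benzyloxy)-3-{4-[2-(2,5-bis(benzyloxy)phenyl)ethyl]phenoxy}phenyl]propanoate | CCOC(=O)CCc1ccc(OCc2ccccc2)c(Oc3ccc(CCc4cc(OCc5ccccc5)ccc4OCc6ccccc6)cc3)c1 | intermediate
10 | 3-[4-(benzyloxy)-3-{4-[2-(2,5-bis(benzyloxy)phenyl)ethyl]phenoxy}phenyl]propanal | O=CCCc1ccc(OCc2ccccc2)c(Oc3ccc(CCc4cc(OCc5ccccc5)ccc4OCc6ccccc6)cc3)c1 | intermediate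
11 | (triphenylphosphoranylidene)acetaldehyde | O=CC=P(c1ccccc1)(c2ccccc2)c3ccccc3 | starting material
12 | (E)-5-[4-(benzyloxy)-3-{4-[2-(2,5-bis(benzyloxy)phenyl)ethyl]phenoxy}phenyl]pent-2-enal | O=C/C=C/CCc1ccc(OCc2ccccc2)c(Oc3ccc(CCc4cc(OCc5ccccc5)ccc4OCc6ccccc6)cc3)c1 | intermediate
13 | ethyl acetoacetate | CCOC(=O)CC(C)=O | starting material
14 | ethyl 2-acetyl-3-(2-Ar-ethyl)-5-oxopentanoate (Michael adduct, racemic mixture of diastereomers) | CCOC(=O)C(C(C)=O)C(CC=O)CCc1ccc(OCc2ccccc2)c(Oc3ccc(CCc4cc(OCc5ccccc5)ccc4OCc6ccccc6)cc3)c1 | intermediate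
15 | ethyl 4-hydroxy-2-oxo-6-(2-Ar-ethyl)cyclohexane-1-carboxylate (aldol adduct, racemic mixture of diastereomers) | CCOC(=O)C1C(=O)CC(O)CC1CCc2ccc(OCc3ccccc3)c(Oc4ccc(CCc5cc(OCc6ccccc6)ccc5OCc7ccccc7)cc4)c2 | intermediate
16 | racemic trans ethyl (1R*,6S*)-6-(2-Ar-ethyl)-2-oxocyclohex-3-ene-1-carboxylate (one enantiomer drawn) | CCOC(=O)[C@H]1C(=O)C=CC[C@@H]1CCc2ccc(OCc3ccccc3)c(Oc4ccc(CCc5cc(OCc6ccccc6)ccc5OCc7ccccc7)cc4)c2 | intermediate
17 | ethyl 2-hydroxy-6-(2-Ar-ethyl)benzoate | CCOC(=O)c1c(O)cccc1CCc2ccc(OCc3ccccc3)c(Oc4ccc(CCc5cc(OCc6ccccc6)ccc5OCc7ccccc7)cc4)c2 | intermediate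
18 | ethyl 2-methoxy-6-(2-Ar-ethyl)benzoate | CCOC(=O)c1c(OC)cccc1CCc2ccc(OCc3ccccc3)c(Oc4ccc(CCc5cc(OCc6ccccc6)ccc5OCc7ccccc7)cc4)c2 | intermediate
19 | 2-methoxy-6-(2-Ar-ethyl)benzoic acid | OC(=O)c1c(OC)cccc1CCc2ccc(OCc3ccccc3)c(Oc4ccc(CCc5cc(OCc6ccccc6)ccc5OCc7ccccc7)cc4)c2 | intermediate
20 | 1,4-bis(benzyloxy)-2-{2-[4-(2-(benzyloxy)-5-[2-(3-methoxyphenyl)ethyl]phenoxy)phenyl]ethyl}benzene | COc1cccc(CCc2ccc(OCc3ccccc3)c(Oc4ccc(CCc5cc(OCc6ccccc6)ccc5OCc7ccccc7)cc4)c2)c1 | intermediate
21 | 2-{2-[4-(2-hydroxy-5-[2-(3-methoxyphenyl)ethyl]phenoxy)phenyl]ethyl}benzene-1,4-diol | COc1cccc(CCc2ccc(O)c(Oc3ccc(CCc4cc(O)ccc4O)cc3)c2)c1 | target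

**Step count and risks**

Total step count: 13. Longest linear sequence: 12 steps (steps 1, 2 and 4 to 13, from 2,5-dihydroxybenzaldehyde); step 3 is the one branch.

Steps most likely to fail:

Step 8 (key annulation). The enal may be lost to 1,2-addition or Knoevenagel-type condensation at the aldehyde, to base-induced self-condensation through its γ-position, or to a second Michael addition, and the sequence may stall before dehydration. Fallback: setting out from 12, conjugate addition is enforced by iminium-ion catalysis instead of base. tert-Butyl acetoacetate and racemic 2-[diphenyl(trimethylsilyloxy)methyl]pyrrolidine (10 mol %) in toluene at rt should give the Michael adduct tert-butyl 2-acetyl-3-(2-Ar-ethyl)-5-oxopentanoate F1. TsOH·H2O in toluene at 80 °C should then bring about aldol condensation, loss of 2-methylpropene and decarboxylation in the same pot to give racemic 5-(2-Ar-ethyl)cyclohex-2-en-1-one F2. Aerobic dehydrogenation (Pd(O2CCF3)2 5 mol %, 2-(dimethylamino)pyridine, TsOH, O2 1 atm, DMSO, 80 °C) should give 3-(2-Ar-ethyl)phenol F3, and MeI/K2CO3 in DMF brings the material back to the route at 20. This variant gives up the salicylate stage but keeps the same ring construction.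

Step 9 (dehydrogenation). Hydride abstraction by DDQ at the benzylic CH2 groups next to the dialkoxy-substituted rings, or oxidative loss of a benzyl ether, may compete with dehydrogenation of the ring. Fallback: setting out from 16, the oxidation is done by α-selenenylation and selenoxide elimination, which touches only the β-keto ester. PhSeCl and pyridine in CH2Cl2 at 0 °C should give ethyl 2-oxo-1-(phenylselanyl)-6-(2-Ar-ethyl)cyclohex-3-ene-1-carboxylate F4, with selenium expected anti to the side chain and therefore syn to the C6 hydrogen. Aqueous H2O2 at 0 °C to rt should oxidise it to the selenoxide ethyl 2-oxo-1-(phenylseleninyl)-6-(2-Ar-ethyl)cyclohex-3-ene-1-carboxylate F5, which is not isolated. Syn elimination then gives the cross-conjugated dienone ethyl 6-oxo-2-(2-Ar-ethyl)cyclohexa-1,4-diene-1-carboxylate F6, which enolises at once to 17, where the route is rejoined.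

Step 4 (Ullmann coupling). Slow turnover with the ortho-alkoxy, chelating phenoxide may lead to stalled coupling and hydrodebromination of the aryl bromide. Fallback: setting out from 7 and 2, the diaryl ether is made by nucleophilic aromatic substitution and the stilbene afterwards.
- Phenol 7 with 4-fluorobenzaldehyde (K2CO3, DMF, 120 °C) should give ethyl (E)-3-[4-(benzyloxy)-3-(4-formylphenoxy)phenyl]prop-2-enoate F7.
- Aldehyde 2 is reduced (NaBH4, THF–MeOH, 0 °C) to [2,5-bis(benzyloxy)phenyl]methanol F8, converted with PBr3 (CH2Cl2, 0 °C) into 1,4-bis(benzyloxy)-2-(bromomethyl)benzene F9, and heated with PPh3 in toluene to give [2,5-bis(benzyloxy)benzyl]triphenylphosphonium bromide F10.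
- Wittig reaction of F10 with F7 (K2CO3, 18-crown-6, CH2Cl2, reflux) should give 8 together with its (Z)-stilbene isomer ethyl (E)-3-[4-(benzyloxy)-3-{4-[(Z)-2-(2,5-bis(benzyloxy)phenyl)ethenyl]phenoxy}phenyl]prop-2-enoate F11. Step 5 reduces both alike, so the route is rejoined at 9.

**Further compounds**

F1 | step 8 | tert-butyl 2-acetyl-3-(2-Ar-ethyl)-5-oxopentanoate (racemic mixture of diastereomers) | CC(=O)C(C(=O)OC(C)(C)C)C(CC=O)CCc1ccc(OCc2ccccc2)c(Oc3ccc(CCc4cc(OCc5ccccc5)ccc4OCc6ccccc6)cc3)c1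
F2 | step 8 | racemic 5-(2-Ar-ethyl)cyclohex-2-en-1-one | O=C1C=CCC(CCc2ccc(OCc3ccccc3)c(Oc4ccc(CCc5cc(OCc6ccccc6)ccc5OCc7ccccc7)cc4)c2)C1
F3 | step 8 | 3-(2-Ar-ethyl)phenol | Oc1cccc(CCc2ccc(OCc3ccccc3)c(Oc4ccc(CCc5cc(OCc6ccccc6)ccc5OCc7ccccc7)cc4)c2)c1
F4 | step 9 | racemic ethyl 2-oxo-1-(phenylselanyl)-6-(2-Ar-ethyl)cyclohex-3-ene-1-carboxylate, selenium anti to the side chain (one enantiomer drawn) | CCOC(=O)[C@]1([Se]c2ccccc2)C(=O)C=CC[C@@H]1CCc3ccc(OCc4ccccc4)c(Oc5ccc(CCc6cc(OCc7ccccc7)ccc6OCc8ccccc8)cc5)c3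
F5 | step 9 | racemic ethyl 2-oxo-1-(phenylseleninyl)-6-(2-Ar-ethyl)cyclohex-3-ene-1-carboxylate (selenoxide, configuration at selenium not defined) | CCOC(=O)[C@]1([Se](=O)c2ccccc2)C(=O)C=CC[C@@H]1CCc3ccc(OCc4ccccc4)c(Oc5ccc(CCc6cc(OCc7ccccc7)ccc6OCc8ccccc8)cc5)c3
F6 | step 9 | ethyl 6-oxo-2-(2-Ar-ethyl)cyclohexa-1,4-diene-1-carboxylate | CCOC(=O)C1=C(CCc2ccc(OCc3ccccc3)c(Oc4ccc(CCc5cc(OCc6ccccc6)ccc5OCc7ccccc7)cc4)c2)CC=CC1=O
F7 | step 4 | ethyl (E)-3-[4-(benzyloxy)-3-(4-formylphenoxy)phenyl]prop-2-enoate | CCOC(=O)/C=C/c1ccc(OCc2ccccc2)c(Oc3ccc(C=O)cc3)c1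
F8 | step 4 | [2,5-bis(benzyloxy)phenyl]methanol | OCc1cc(OCc2ccccc2)ccc1OCc3ccccc3
F9 | step 4 | 1,4-bis(benzyloxy)-2-(bromomethyl)benzene | BrCc1cc(OCc2ccccc2)ccc1OCc3ccccc3
F10 | step 4 | [2,5-bis(benzyloxy)benzyl]triphenylphosphonium bromide | [Br-].c1ccc(cc1)[P+](Cc2cc(OCc3ccccc3)ccc2OCc4ccccc4)(c5ccccc5)c6ccccc6
F11 | step 4 | ethyl (E)-3-[4-(benzyloxy)-3-{4-[(Z)-2-(2,5-bis(benzyloxy)phenyl)ethenyl]phenoxy}phenyl]prop-2-enoate | CCOC(=O)/C=C/c1ccc(OCc2ccccc2)c(Oc3ccc(/C=C\c4cc(OCc5ccccc5)ccc4OCc6ccccc6)cc3)c1
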